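Late in the south run, between 1.00 min and 2.50 min, starting material falls from 8.9 % to 1.8 % and target from 7.2 % to 2.9 %. The tail half-life of starting material, the time in which its late remainder halves, is therefore 0.651 min, and the same reckoning gives 1.14 min for target.

all flasks: gas phase 110 mM (held)
- south: starting material 0.25 M; the very flask that is asked about, followed so far
- north: starting material 0.17 M; run made earlier
- flask: starting material 0.25 M; time 5.0 min

| run | time / min | target / % | starting material / % |
|---|---|---|---|
| south | 0.167 | 7.5 | 43.3 |
| south | 0.200 | 7.5 | 36.3 |
| south | 0.500 | 8.6 | 18.8 |
| south | 1.00 | 7.2 | 8.9 |
| south | 2.50 | 2.9 | 1.8 |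
| north | 0.167 | 8.6 | 42.4 |
| north | 0.250 | 10.6 | 31.2 |
| north | 0.500 | 10.6 | 18.9 |
| north | 1.33 | 8.0 | 6.5 |
| north | 4.00 | 0.3 | 0 |

(standard deviation of a reading: 0.5 percentage points)

- at the start none of the gas phase is in solution

- the best time, 5.0 min at the latest, for target
- the amount of target, in percent of the starting material charged, at that time

Two chemists dispute where target peaks in the south flask, which is the flask asked about. The first takes two first-order steps in series, starting material to target to loss, with these late half-lives. The formula for such a chain puts the peak at 1.23 min, later than the reading of 7.2 % at 1.00 min.

The second starts from the first reading of each run. The first half-life of starting material is 0.138 min in south and 0.135 min in north, although the charges are 0.25 M and 0.17 M, and it is shorter than the tail half-life. So she carries the flat top of north, between 0.250 min and 0.500 min, over to south.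

I side with the second, since the south reading at 0.500 min stands 1.4 percentage points above the one at 1.00 min, against a scatter of 0.5 points. My own reckoning puts the peak near 0.375 min, a little above 8.6 %.

The forecast takes the same side, with 0.4 min (from 0.25 min to 0.6 min) and 8.7 % (from 8 % to 9.5 %), “with a broad, flat top”.

The south flask peaks at 0.367 min with 8.81 % of target, earlier than the chain's time.

    dissolved gas + target → over-reacted product (k = 0.330 /M/s)
    starting material ⇌ dormant form (K = 1.10, k = 0.0780 /s)
    dissolved gas → decomposed reagent (k = 0.0310 /s)
    starting material + target → side product (k = 1.10 /M/s)
    starting material + dissolved gas → target (k = 0.390 /M/s)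
    gas phase ⇌ dissolved gas, rate k6*(csat - [dissolved gas]) (kL = 0.320 /s)

At that peak the south flask holds 23.0 % starting material and more as dormant form, a resting state, at 33.6 %. The first chemist's first-order count of starting material belongs to the tail. Counting tail half-lives from the south reading of 1.8 % at 2.50 min gives 0.126 % of starting material at 5.0 min, and the south flask holds 0.13 %. In the north run, the count with the same half-life from 6.5 % at 1.33 min gives 0.379 % at 4.00 min, where the reading is 0 %, with a scatter of 0.5 points.

The runs were generated by integration with made-up constants, noise included.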